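## Retrosynthetic overview

1. Target 20 ⇒ 19 + 18, and 19 ⇒ 14 + 16: two successive catalyst-controlled Friedel–Crafts/Michael alkylations form both aryl–CH bonds and both stereocentres (isopropyl-bearing centre first, isobutyl-bearing centre second).
2. 16 and 18 ⇒ syncarpic acid 9 + isobutyraldehyde 15 or isovaleraldehyde 17 (Knoevenagel condensation).
3. 9 ⇒ 2,2,4,4-tetramethylcyclobutane-1,3-dione 3 + ethoxyacetylene 4 by an anionic two-carbon ring expansion (4 → 6), the key step; 3 ⇒ two molecules of isobutyryl chloride 1 by dimethylketene dimerisation.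
4. 14 ⇒ phloroglucinol 12 + hexanoyl chloride 13 (Friedel–Crafts acylation); 12 ⇒ benzene 10 (triple C–H borylation, then oxidation).
5. Ring order: the four-membered ring of 3, then its expansion to the six-membered trione ring of 9 (used twice); the arene ring comes from benzene; no ring is formed after step 2.

Assumption: the facial sense of the cinchona squaramide cannot be predicted with certainty, so the route is written for the quinine-derived catalyst giving Si-face attack (R); if a test reaction shows the opposite sense, its quinidine-derived pseudoenantiomer is used in steps 7 and 8.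

## Route

Step 1
Reactants: 1 isobutyryl chloride (2-methylpropanoyl chloride), two molecules per molecule of product
Product: 3 2,2,4,4-tetramethylcyclobutane-1,3-dione, via dimethylketene 2 (not isolated)
Conditions: Et3N (1.1 equiv per 1), Et2O, reflux; filter, sublime
Reagents that add atoms: isobutyryl chloride (the second molecule of 1, which supplies the second C4O half of 3), CC(C)C(=O)Cl
Why: Et3N dehydrochlorinates each of the two molecules of 1 to dimethylketene 2, and two molecules of 2 dimerise head-to-tail in a thermal [2+2] cycloaddition (ketene dimerisation) to the symmetrical 1,3-dione 3; no stereocentre is formed.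

Step 2
Reactants: 3 2,2,4,4-tetramethylcyclobutane-1,3-dione; 4 ethoxyacetylene (ethoxyethyne)
Product: 9 syncarpic acid (2,2,4,4-tetramethylcyclohexane-1,3,5-trione), via lithium ethoxyacetylide 5 (not isolated), via lithium cyclobutanolate adduct 6 (not isolated), via ring-opened ynone enolate 7 (not isolated), via ethyl enol ether 8 (not isolated)
Conditions: 4, n-BuLi (1.0 equiv), THF, −78 °C; add 3, −78 °C; t-BuOH (1.0 equiv, proton shuttle, recovered unchanged after the acid work-up), −78 → 45 °C; then 2 M aq. HCl, 23 → 45 °C
Reagents that add atoms: water, O (supplies the oxygen at C5 when the enol ether is hydrolysed)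
Why: Proposed new method: an anionic two-carbon ring expansion (formal insertion of a ketene unit into a ring C–C bond) in which acetylide 5 adds to the strained ketone of 3, alkoxide 6 opens by strain-driven retro-aldol fragmentation to enolate 7, whose alkoxy-ynone has no acidic C–H that could quench it, and the tetrasubstituted enolate carbon closes by 6-endo-dig conjugate addition onto the ethoxy-bearing alkyne carbon (t-BuOH protonates the resulting vinyl anion) to give vinylogous ester 8, which aqueous acid hydrolyses to 9; the closest known reaction types are the alkoxide-mediated insertion of dimethylketene into 3 to give hexamethylcyclohexane-1,3,5-trione, the base-induced ring opening of organometallic adducts of 3 to β-diketones, and 6-endo-dig Michael cyclisations of enolates onto ynones; no stereocentre is formed.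

Step 3
Reactants: 10 benzene
Product: 12 phloroglucinol (benzene-1,3,5-triol), via 1,3,5-tris(pinacolatoboryl)benzene 11 (not isolated)
Conditions: B2pin2 (1.8 equiv; 1.5 equiv is consumed because both boron atoms are used), [Ir(OMe)(cod)]2 (1.5 mol%), dtbpy (3 mol%), cyclohexane, 80 °C; then Oxone, acetone–H2O, 23 °C
Reagents that add atoms: bis(pinacolato)diboron, CC1(C)OB(OC1(C)C)B1OC(C)(C)C(C)(C)O1 (Bpin groups of 11); Oxone (potassium peroxymonosulfate), [K+].[O-]S(=O)(=O)OO (the three O of 12)
Why: Sterically controlled Ir-catalysed C–H borylation puts each new Bpin meta to those already present (PhBpin reacts meta:para about 2:1 and only the 1,3-isomer can be borylated again, so about two thirds of the material can reach 11 and the para by-product is removed after oxidation as hydroquinone), and Oxone then converts each C–B bond into C–OH at the same position (boronate oxidation); no stereocentre is formed.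

Step 4
Reactants: 12 phloroglucinol; 13 hexanoyl chloride
Product: 14 1-(2,4,6-trihydroxyphenyl)hexan-1-one (hexanoylphloroglucinol)
Conditions: AlCl3 (4 equiv), PhNO2, 80 °C; then 1 M HCl, 0 °C
Reagents that add atoms: none
Why: Friedel–Crafts C-acylation of the electron-rich triol stops after one acylation because the chelated acyl group deactivates the ring, and the three ring positions of 12 are equivalent; no stereocentre is formed.

Step 5
Reactants: 9 syncarpic acid; 15 isobutyraldehyde (2-methylpropanal)
Product: 16 2,2,4,4-tetramethyl-6-(2-methylpropylidene)cyclohexane-1,3,5-trione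
Conditions: 15 (3 equiv), piperidine (10 mol%), AcOH (10 mol%), 4 Å MS, CH2Cl2, 0 → 23 °C; dil. HCl wash
Reagents that add atoms: none
Why: Amine-catalysed Knoevenagel condensation at the only CH2 of 9; the flanking gem-dimethyl groups and the excess volatile aldehyde suppress a second Michael addition of 9, and the symmetrical trione allows no E/Z isomers; no stereocentre is formed.

Step 6
Reactants: 9 syncarpic acid; 17 isovaleraldehyde (3-methylbutanal)
Product: 18 2,2,4,4-tetramethyl-6-(3-methylbutylidene)cyclohexane-1,3,5-trione
Conditions: 17 (2 equiv), piperidine (10 mol%), AcOH (10 mol%), 4 Å MS, CH2Cl2, 0 °C; dil. HCl wash; used at once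
Reagents that add atoms: none
Why: The same Knoevenagel condensation; the product is kept cold and used directly because its γ-CH2 allows slow isomerisation to the deconjugated dienol; no stereocentre is formed.

Step 7
Reactants: 14 1-(2,4,6-trihydroxyphenyl)hexan-1-one; 16 2,2,4,4-tetramethyl-6-(2-methylpropylidene)cyclohexane-1,3,5-trione
Product: 19 1-{2,4,6-trihydroxy-3-[(1R)-1-(2-hydroxy-3,3,5,5-tetramethyl-4,6-dioxocyclohex-1-en-1-yl)-2-methylpropyl]phenyl}hexan-1-one
Conditions: 14 (2.0 equiv), quinine-derived (9-amino-9-deoxy-epi-quinine) 3,5-bis(trifluoromethyl)phenyl squaramide (10 mol%), 4 Å MS, toluene–CH2Cl2, −30 °C, slow addition of 16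
Reagents that add atoms: none
Why: Enantioselective Friedel–Crafts-type Michael addition under bifunctional Brønsted base/hydrogen-bond catalysis, in which the quinuclidine engages the 4-OH of 14 and the squaramide binds the 1,3-dione of 16, so that ring carbon C3 attacks the Si face of the alkylidene carbon and sets the (R) centre, while excess 14 and slow addition of 16 suppress double alkylation.

Step 8
Reactants: 19 the (R)-mono-adduct; 18 2,2,4,4-tetramethyl-6-(3-methylbutylidene)cyclohexane-1,3,5-trione
Product: 20 1-{2,4,6-trihydroxy-3-[(1R)-1-(2-hydroxy-3,3,5,5-tetramethyl-4,6-dioxocyclohex-1-en-1-yl)-3-methylbutyl]-5-[(1R)-1-(2-hydroxy-3,3,5,5-tetramethyl-4,6-dioxocyclohex-1-en-1-yl)-2-methylpropyl]phenyl}hexan-1-one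
Conditions: 18 (1.3 equiv), same squaramide (10 mol%), 4 Å MS, toluene–CH2Cl2, −20 °C
Reagents that add atoms: none
Why: A second Friedel–Crafts-type Michael addition at the only free ring position under the same catalyst control (Si-face attack on the alkylidene carbon of 18) sets the second (R) centre, the remote first centre is not touched at −20 °C (no retro-Michael), and the (S,R) diastereomer that comes from the minor enantiomer of 19 is removed by chromatography, which raises the ee of 20.

## Compound list

1 | isobutyryl chloride | CC(C)C(=O)Cl | starting material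
2 | dimethylketene | CC(C)=C=O | intermediate (not isolated)
3 | 2,2,4,4-tetramethylcyclobutane-1,3-dione | CC1(C)C(=O)C(C)(C)C1=O | intermediate
4 | ethoxyacetylene | CCOC#C | starting material
5 | lithium ethoxyacetylide | CCOC#[C-].[Li+] | intermediate (not isolated)
6 | lithium 1-(ethoxyethynyl)-2,2,4,4-tetramethyl-3-oxocyclobutan-1-olate | CCOC#CC1([O-])C(C)(C)C(=O)C1(C)C.[Li+] | intermediate (not isolated)
7 | lithium 7-ethoxy-2,4,4-trimethyl-5-oxohept-2-en-6-yn-3-olate | CCOC#CC(=O)C(C)(C)C([O-])=C(C)C.[Li+] | intermediate (not isolated)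
8 | 5-ethoxy-2,2,6,6-tetramethylcyclohex-4-ene-1,3-dione (syncarpic acid ethyl enol ether) | CCOC1=CC(=O)C(C)(C)C(=O)C1(C)C | intermediate (not isolated)
9 | syncarpic acid (2,2,4,4-tetramethylcyclohexane-1,3,5-trione) | CC1(C)C(=O)CC(=O)C(C)(C)C1=O | intermediate
10 | benzene | c1ccccc1 | starting material
11 | 1,3,5-tris(4,4,5,5-tetramethyl-1,3,2-dioxaborolan-2-yl)benzene | CC1(C)OB(OC1(C)C)c1cc(B2OC(C)(C)C(C)(C)O2)cc(B2OC(C)(C)C(C)(C)O2)c1 | intermediate (not isolated)
12 | phloroglucinol (benzene-1,3,5-triol) | Oc1cc(O)cc(O)c1 | intermediate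
13 | hexanoyl chloride | CCCCCC(=O)Cl | starting material
14 | 1-(2,4,6-trihydroxyphenyl)hexan-1-one | CCCCCC(=O)c1c(O)cc(O)cc1O | intermediate
15 | isobutyraldehyde | CC(C)C=O | starting material
16 | 2,2,4,4-tetramethyl-6-(2-methylpropylidene)cyclohexane-1,3,5-trione | CC(C)C=C1C(=O)C(C)(C)C(=O)C(C)(C)C1=O | intermediate
17 | isovaleraldehyde | CC(C)CC=O | starting material
18 | 2,2,4,4-tetramethyl-6-(3-methylbutylidene)cyclohexane-1,3,5-trione | CC(C)CC=C1C(=O)C(C)(C)C(=O)C(C)(C)C1=O | intermediate
19 | 1-{2,4,6-trihydroxy-3-[(1R)-1-(2-hydroxy-3,3,5,5-tetramethyl-4,6-dioxocyclohex-1-en-1-yl)-2-methylpropyl]phenyl}hexan-1-one | CCCCCC(=O)c1c(O)cc(O)c([C@H](C2=C(O)C(C)(C)C(=O)C(C)(C)C2=O)C(C)C)c1O | intermediate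
20 | 1-{2,4,6-trihydroxy-3-[(1R)-1-(2-hydroxy-3,3,5,5-tetramethyl-4,6-dioxocyclohex-1-en-1-yl)-3-methylbutyl]-5-[(1R)-1-(2-hydroxy-3,3,5,5-tetramethyl-4,6-dioxocyclohex-1-en-1-yl)-2-methylpropyl]phenyl}hexan-1-one ((R,R)-isomer) | CCCCCC(=O)c1c(O)c([C@@H](CC(C)C)C2=C(O)C(C)(C)C(=O)C(C)(C)C2=O)c(O)c([C@H](C2=C(O)C(C)(C)C(=O)C(C)(C)C2=O)C(C)C)c1O | target

## Step count and risks

Total step count: 8. Longest linear sequence: 5 steps (1 → 3 → 9 → 16 → 19 → 20).

Steps most likely to fail:

Step 2 (the proposed new ring expansion). Enolate 7 may close through oxygen to a dihydropyranone instead of through carbon, or react intermolecularly with the ynone. The fallback uses known chemistry, sets out from 3 and comes back at 9. Catalytic NaOMe in MeOH opens 3 to methyl 2,2,4-trimethyl-3-oxopentanoate F1. Its lithium enolate (LDA, THF, −78 °C) is C-acetylated with acetyl chloride to methyl 2,2,4,4-tetramethyl-3,5-dioxohexanoate F2. Dieckmann cyclisation of the methyl ketone enolate onto the ester (LDA or NaOMe, then acid) gives 9. This stepwise ring opening, acylation and ring closure costs two extra operations.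

Step 3. The statistical para-borylation caps the yield, and isolating water-soluble 12 from pinacol and hydroquinone may be poor. The fallback sets out from 10 and comes back at 12. Friedel–Crafts alkylation of 10 with 2-chloropropane and AlCl3 under equilibrating conditions gives 1,3,5-tri(propan-2-yl)benzene F3. Autoxidation (O2, initiator, aq. Na2CO3, 95 °C) gives 1,3,5-tris(2-hydroperoxypropan-2-yl)benzene F4. Acid-catalysed Hock rearrangement (cat. H2SO4, acetone, 50 °C) gives 12.

Step 7. The product enol is more acidic than the phenol, so the amine catalyst may be held back and the ee may be moderate; double alkylation also competes. The fallback sets out from 14 and 16 and comes back at 19. Addition mediated by an achiral base (Et3N or NaH, THF, 0 °C) gives racemic 1-{2,4,6-trihydroxy-3-[1-(2-hydroxy-3,3,5,5-tetramethyl-4,6-dioxocyclohex-1-en-1-yl)-2-methylpropyl]phenyl}hexan-1-one F5. Preparative chiral SFC resolves it into 19 and the (S)-enantiomer F6. F6 is returned to F5 by base-induced retro-Michael/Michael equilibration and resolved again.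

## Further compounds

F1 | step 2 | methyl 2,2,4-trimethyl-3-oxopentanoate | COC(=O)C(C)(C)C(=O)C(C)C
F2 | step 2 | methyl 2,2,4,4-tetramethyl-3,5-dioxohexanoate | COC(=O)C(C)(C)C(=O)C(C)(C)C(C)=O
F3 | step 3 | 1,3,5-tri(propan-2-yl)benzene | CC(C)c1cc(C(C)C)cc(C(C)C)c1
F4 | step 3 | 1,3,5-tris(2-hydroperoxypropan-2-yl)benzene | CC(C)(OO)c1cc(C(C)(C)OO)cc(C(C)(C)OO)c1
F5 | step 7 | racemic 1-{2,4,6-trihydroxy-3-[1-(2-hydroxy-3,3,5,5-tetramethyl-4,6-dioxocyclohex-1-en-1-yl)-2-methylpropyl]phenyl}hexan-1-one | CCCCCC(=O)c1c(O)cc(O)c(C(C2=C(O)C(C)(C)C(=O)C(C)(C)C2=O)C(C)C)c1O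
F6 | step 7 | 1-{2,4,6-trihydroxy-3-[(1S)-1-(2-hydroxy-3,3,5,5-tetramethyl-4,6-dioxocyclohex-1-en-1-yl)-2-methylpropyl]phenyl}hexan-1-one | CCCCCC(=O)c1c(O)cc(O)c([C@@H](C2=C(O)C(C)(C)C(=O)C(C)(C)C2=O)C(C)C)c1O
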